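The target is disconnected at C3–C3a and at the exocyclic CH2–O bond of the dihydrofuran (ring B). C3 carries both the benzo ring A (through C3a) and a CH2–O arm, so an aryl radical at C3a, ortho to O1, can add 5-exo to the vinyl group of an aryl 1-arylallyl ether, and the resulting primary radical can take its oxygen from TEMPO. One operation thus closes ring B, forms C3–C3a and the C–O bond, and sets C3 trans to the C2 aryl group. The precursor is the (S)-ether of acetal-masked 5-iodovanillin with a silyl-protected sinapyl unit; C2 is installed beforehand by iridium-catalysed branched-selective allylic etherification.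

Key step: step 7

Remark (assumption on the chemistry): the (Sa,Sc,Sc) antipode of the phosphoramidite in step 6 is taken to deliver the (S)-ether, following the usual sense of induction of these catalysts with aryl-substituted allyl carbonates; the configuration of 9 is to be confirmed on first preparation and the ligand antipode exchanged if needed.

Design note: the ring A formyl group stays masked as the dioxolane through steps 6 and 7, so the aryloxide remains a good nucleophile and a poor leaving group. After the key step the aldehyde is released and olefinated before the N–O bond is reduced, so no free aldehyde meets zinc. The silyl ether on the 4-hydroxy-3,5-dimethoxyphenyl ring C is kept to the last step, so no free para-phenol can open ring B through a quinone methide.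

Step 1
Reactants: 1 syringaldehyde
Product: 2 3,5-dimethoxy-4-(triisopropylsilyloxy)benzaldehyde
Conditions: i-Pr3SiCl, imidazole, DMF, rt
Reagents that add atoms: triisopropylsilyl chloride, CC(C)[Si](Cl)(C(C)C)C(C)C
Why: Silyl ether formation: imidazole-activated i-Pr3SiCl silylates the acidic phenol, and the bulky silyl group should then withstand hydride, base, radical and mild acid conditions until the last step.

Step 2
Reactants: 2 3,5-dimethoxy-4-(triisopropylsilyloxy)benzaldehyde
Product: 3 ethyl (E)-3-[3,5-dimethoxy-4-(triisopropylsilyloxy)phenyl]prop-2-enoate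
Conditions: Ph3P=CHCO2Et, toluene, 90 °C
Reagents that add atoms: ethyl (triphenylphosphoranylidene)acetate, CCOC(=O)C=P(c1ccccc1)(c1ccccc1)c1ccccc1
Why: Wittig olefination; a stabilised ylide reacts with an aromatic aldehyde to give the (E)-alkene almost exclusively.

Step 3
Reactants: 3 ethyl (E)-3-[3,5-dimethoxy-4-(triisopropylsilyloxy)phenyl]prop-2-enoate
Product: 4 (E)-3-[3,5-dimethoxy-4-(triisopropylsilyloxy)phenyl]prop-2-en-1-ol
Conditions: i-Bu2AlH, CH2Cl2, −78 °C; aq. potassium sodium tartrate work-up
Reagents that add atoms: none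
Why: Hydride reduction of the conjugated ester: i-Bu2AlH at low temperature reduces the ester 1,2-selectively to the allylic alcohol without touching the alkene or the aryl silyl ether.

Step 4
Reactants: 4 (E)-3-[3,5-dimethoxy-4-(triisopropylsilyloxy)phenyl]prop-2-en-1-ol
Product: 5 (E)-3-[3,5-dimethoxy-4-(triisopropylsilyloxy)phenyl]prop-2-en-1-yl methyl carbonate
Conditions: ClCO2Me, pyridine, CH2Cl2, 0 °C
Reagents that add atoms: methyl chloroformate, COC(=O)Cl
Why: Acylation of the primary alcohol with a chloroformate (carbonate formation) supplies the leaving group that the iridium catalyst ionizes in step 6.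

Step 5
Reactants: 6 5-iodovanillin
Product: 7 4-(1,3-dioxolan-2-yl)-2-iodo-6-methoxyphenol
Conditions: HOCH2CH2OH, TsOH·H2O (cat.), toluene, reflux with a water separator; Et3N quench
Reagents that add atoms: ethylene glycol, OCCO
Why: Acid-catalysed acetalization with azeotropic removal of water; masking the formyl group keeps the phenoxide electron-rich enough to be a competent nucleophile and a poor leaving group in step 6.

Step 6
Reactants: 7 4-(1,3-dioxolan-2-yl)-2-iodo-6-methoxyphenol, 5 (E)-3-[3,5-dimethoxy-4-(triisopropylsilyloxy)phenyl]prop-2-en-1-yl methyl carbonate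
Product: 9 2-{4-[(1S)-1-[3,5-dimethoxy-4-(triisopropylsilyloxy)phenyl]prop-2-en-1-yloxy]-3-iodo-5-methoxyphenyl}-1,3-dioxolane, via sodium phenolate 8 (not isolated)
Conditions: NaH, THF, 0 °C; then 5, [Ir(cod)Cl]2 (2 mol %), (Sa,Sc,Sc)-O,O′-(1,1′-binaphthyl-2,2′-diyl) N,N-bis(1-phenylethyl)phosphoramidite (4 mol %, catalyst preactivated with n-PrNH2), THF, rt to 50 °C; stopped at full conversion
Reagents that add atoms: none
Why: Iridium-catalysed asymmetric allylic substitution (allylic etherification): the cyclometalated iridium–phosphoramidite catalyst ionizes the linear carbonate and the aryloxide attacks the aryl-substituted allyl terminus, so the branched ether should form and the C2 stereocentre is set as (S) by the chiral ligand.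

Step 7
Reactants: 9 2-{4-[(1S)-1-[3,5-dimethoxy-4-(triisopropylsilyloxy)phenyl]prop-2-en-1-yloxy]-3-iodo-5-methoxyphenyl}-1,3-dioxolane, 10 TEMPO (2,2,6,6-tetramethylpiperidin-1-oxyl)
Product: 13 (2S,3R)-trans-2-[3,5-dimethoxy-4-(triisopropylsilyloxy)phenyl]-5-(1,3-dioxolan-2-yl)-7-methoxy-3-{[(2,2,6,6-tetramethylpiperidin-1-yl)oxy]methyl}-2,3-dihydrobenzofuran, via aryl radical 11 (not isolated), via primary alkyl radical 12 (not isolated)
Conditions: Bu3SnH (added in portions), TEMPO (excess), toluene (about 0.02 M), 70 °C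
Reagents that add atoms: none
Why: Stannyl radicals, formed as TEMPO abstracts hydrogen from Bu3SnH, take the iodine atom from 9 and leave the sigma aryl radical 11 at C3a, which adds to the internal carbon of the vinyl group to give the primary radical 12, and 12 couples at oxygen with the persistent nitroxide 10. The closest known reaction type is the tin hydride/TEMPO aryl radical cyclization–trapping sequence of ortho-iodophenyl allyl ethers and ortho-iodo-N-allylanilines (radical carbo-oxygenation of an alkene). Ring B closes in the 5-exo-trig mode, which for an ortho-allyloxyaryl radical is far faster than 6-endo attack at the terminal carbon. The new C3 centre is set by the C2 centre already present: in the chair-like transition state the C2 aryl group lies pseudo-equatorial, so the exocyclic carbon should end up trans to it, which corresponds to (2S,3R). The step needs ring closure to outrun direct capture of 11 by TEMPO or Bu3SnH and a 1,4-hydrogen shift from the C2–H bond; the rigid ortho-oxygen tether, high dilution and the strained five-membered transition state of that shift secure this. Rapid nitroxide capture also denies 12 the time for a neophyl-type 1,2-aryl shift or for reduction to a methyl group.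

Step 8
Reactants: 13 (2S,3R)-trans-2-[3,5-dimethoxy-4-(triisopropylsilyloxy)phenyl]-5-(1,3-dioxolan-2-yl)-7-methoxy-3-{[(2,2,6,6-tetramethylpiperidin-1-yl)oxy]methyl}-2,3-dihydrobenzofuran
Product: 14 (2S,3R)-2-[3,5-dimethoxy-4-(triisopropylsilyloxy)phenyl]-7-methoxy-3-{[(2,2,6,6-tetramethylpiperidin-1-yl)oxy]methyl}-2,3-dihydrobenzofuran-5-carbaldehyde
Conditions: AcOH/THF/H2O (3:1:1), 40 °C
Reagents that add atoms: water, O
Why: Acid-catalysed acetal hydrolysis: the electron-rich aryl dioxolane opens in warm aqueous acetic acid, conditions under which the alkoxyamine, the aryl silyl ether and the benzylic C2–O bond should persist.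

Step 9
Reactants: 14 (2S,3R)-2-[3,5-dimethoxy-4-(triisopropylsilyloxy)phenyl]-7-methoxy-3-{[(2,2,6,6-tetramethylpiperidin-1-yl)oxy]methyl}-2,3-dihydrobenzofuran-5-carbaldehyde
Product: 16 (E)-3-[(2S,3R)-2-[3,5-dimethoxy-4-(triisopropylsilyloxy)phenyl]-7-methoxy-3-{[(2,2,6,6-tetramethylpiperidin-1-yl)oxy]methyl}-2,3-dihydrobenzofuran-5-yl]prop-2-enoic acid, via arylidenemalonic acid 15 (not isolated)
Conditions: CH2(CO2H)2, pyridine, piperidine (cat.), 85 °C
Reagents that add atoms: malonic acid, OC(=O)CC(=O)O
Why: Knoevenagel–Doebner condensation: the aldehyde condenses with malonic acid and the arylidenemalonic acid 15 loses CO2 in hot pyridine to give the (E)-acrylic acid, the stereocentres at C2 and C3 being remote from the basic site.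

Step 10
Reactants: 16 (E)-3-[(2S,3R)-2-[3,5-dimethoxy-4-(triisopropylsilyloxy)phenyl]-7-methoxy-3-{[(2,2,6,6-tetramethylpiperidin-1-yl)oxy]methyl}-2,3-dihydrobenzofuran-5-yl]prop-2-enoic acid
Product: 17 (E)-3-[(2S,3R)-2-[3,5-dimethoxy-4-(triisopropylsilyloxy)phenyl]-3-(hydroxymethyl)-7-methoxy-2,3-dihydrobenzofuran-5-yl]prop-2-enoic acid
Conditions: Zn dust, AcOH/THF/H2O (3:1:1), 70 °C
Reagents that add atoms: none
Why: Reductive N–O bond cleavage by dissolving metal: electron transfer from Zn in acetic acid severs the weak N–O bond of the alkoxyamine and releases the primary alcohol, while the acrylic acid and the aryl silyl ether should not be reduced under these conditions.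

Step 11
Reactants: 17 (E)-3-[(2S,3R)-2-[3,5-dimethoxy-4-(triisopropylsilyloxy)phenyl]-3-(hydroxymethyl)-7-methoxy-2,3-dihydrobenzofuran-5-yl]prop-2-enoic acid
Product: 18 (E)-3-[(2S,3R)-2-(4-hydroxy-3,5-dimethoxyphenyl)-3-(hydroxymethyl)-7-methoxy-2,3-dihydrobenzofuran-5-yl]prop-2-enoic acid
Conditions: Bu4NF, AcOH, THF, 0 °C to rt; work-up at pH 3
Reagents that add atoms: none
Why: Fluoride-mediated desilylation: the strong Si–F bond drives cleavage of the aryl silyl ether, and acetic acid buffers the phenoxide so that ring B cannot open through a quinone methide and C2 keeps its configuration.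

Compound list
1 | syringaldehyde (4-hydroxy-3,5-dimethoxybenzaldehyde) | COc1cc(C=O)cc(OC)c1O | starting material
2 | 3,5-dimethoxy-4-(triisopropylsilyloxy)benzaldehyde | COc1cc(C=O)cc(OC)c1O[Si](C(C)C)(C(C)C)C(C)C | intermediate
3 | ethyl (E)-3-[3,5-dimethoxy-4-(triisopropylsilyloxy)phenyl]prop-2-enoate | CCOC(=O)/C=C/c1cc(OC)c(O[Si](C(C)C)(C(C)C)C(C)C)c(OC)c1 | intermediate
4 | (E)-3-[3,5-dimethoxy-4-(triisopropylsilyloxy)phenyl]prop-2-en-1-ol | OC/C=C/c1cc(OC)c(O[Si](C(C)C)(C(C)C)C(C)C)c(OC)c1 | intermediate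
5 | (E)-3-[3,5-dimethoxy-4-(triisopropylsilyloxy)phenyl]prop-2-en-1-yl methyl carbonate | COC(=O)OC/C=C/c1cc(OC)c(O[Si](C(C)C)(C(C)C)C(C)C)c(OC)c1 | intermediate
6 | 5-iodovanillin (4-hydroxy-3-iodo-5-methoxybenzaldehyde) | COc1cc(C=O)cc(I)c1O | starting material
7 | 4-(1,3-dioxolan-2-yl)-2-iodo-6-methoxyphenol | COc1cc(C2OCCO2)cc(I)c1O | intermediate
8 | sodium 4-(1,3-dioxolan-2-yl)-2-iodo-6-methoxyphenolate | [Na+].COc1cc(C2OCCO2)cc(I)c1[O-] | intermediate
9 | 2-{4-[(1S)-1-[3,5-dimethoxy-4-(triisopropylsilyloxy)phenyl]prop-2-en-1-yloxy]-3-iodo-5-methoxyphenyl}-1,3-dioxolane | COc1cc([C@H](C=C)Oc2c(OC)cc(C3OCCO3)cc2I)cc(OC)c1O[Si](C(C)C)(C(C)C)C(C)C | intermediate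
10 | TEMPO (2,2,6,6-tetramethylpiperidin-1-oxyl) | CC1(C)CCCC(C)(C)N1[O] | starting material
11 | aryl radical at C3a formed from 9 by loss of the iodine atom, (S) at the ether carbon | COc1cc([C@H](C=C)Oc2c(OC)cc(C3OCCO3)c[c]2)cc(OC)c1O[Si](C(C)C)(C(C)C)C(C)C | intermediate
12 | trans-{2-[3,5-dimethoxy-4-(triisopropylsilyloxy)phenyl]-5-(1,3-dioxolan-2-yl)-7-methoxy-2,3-dihydrobenzofuran-3-yl}methyl radical, (2S), C2 aryl and C3 CH2 trans | COc1cc([C@H]2Oc3c(OC)cc(C4OCCO4)cc3[C@@H]2[CH2])cc(OC)c1O[Si](C(C)C)(C(C)C)C(C)C | intermediate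
13 | (2S,3R)-trans-2-[3,5-dimethoxy-4-(triisopropylsilyloxy)phenyl]-5-(1,3-dioxolan-2-yl)-7-methoxy-3-{[(2,2,6,6-tetramethylpiperidin-1-yl)oxy]methyl}-2,3-dihydrobenzofuran | COc1cc([C@H]2Oc3c(OC)cc(C4OCCO4)cc3[C@@H]2CON5C(C)(C)CCCC5(C)C)cc(OC)c1O[Si](C(C)C)(C(C)C)C(C)C | intermediate
14 | (2S,3R)-2-[3,5-dimethoxy-4-(triisopropylsilyloxy)phenyl]-7-methoxy-3-{[(2,2,6,6-tetramethylpiperidin-1-yl)oxy]methyl}-2,3-dihydrobenzofuran-5-carbaldehyde | COc1cc([C@H]2Oc3c(OC)cc(C=O)cc3[C@@H]2CON4C(C)(C)CCCC4(C)C)cc(OC)c1O[Si](C(C)C)(C(C)C)C(C)C | intermediate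
15 | 2-{[(2S,3R)-2-[3,5-dimethoxy-4-(triisopropylsilyloxy)phenyl]-7-methoxy-3-{[(2,2,6,6-tetramethylpiperidin-1-yl)oxy]methyl}-2,3-dihydrobenzofuran-5-yl]methylidene}propanedioic acid | COc1cc([C@H]2Oc3c(OC)cc(C=C(C(=O)O)C(=O)O)cc3[C@@H]2CON4C(C)(C)CCCC4(C)C)cc(OC)c1O[Si](C(C)C)(C(C)C)C(C)C | intermediate
16 | (E)-3-[(2S,3R)-2-[3,5-dimethoxy-4-(triisopropylsilyloxy)phenyl]-7-methoxy-3-{[(2,2,6,6-tetramethylpiperidin-1-yl)oxy]methyl}-2,3-dihydrobenzofuran-5-yl]prop-2-enoic acid | COc1cc([C@H]2Oc3c(OC)cc(/C=C/C(=O)O)cc3[C@@H]2CON4C(C)(C)CCCC4(C)C)cc(OC)c1O[Si](C(C)C)(C(C)C)C(C)C | intermediate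
17 | (E)-3-[(2S,3R)-2-[3,5-dimethoxy-4-(triisopropylsilyloxy)phenyl]-3-(hydroxymethyl)-7-methoxy-2,3-dihydrobenzofuran-5-yl]prop-2-enoic acid | COc1cc([C@H]2Oc3c(OC)cc(/C=C/C(=O)O)cc3[C@@H]2CO)cc(OC)c1O[Si](C(C)C)(C(C)C)C(C)C | intermediate
18 | (E)-3-[(2S,3R)-2-(4-hydroxy-3,5-dimethoxyphenyl)-3-(hydroxymethyl)-7-methoxy-2,3-dihydrobenzofuran-5-yl]prop-2-enoic acid | COc1cc([C@H]2Oc3c(OC)cc(/C=C/C(=O)O)cc3[C@@H]2CO)cc(OC)c1O | target

Total step count: 11.
Longest linear sequence: 10 steps (steps 1–4 and 6–11, from syringaldehyde); the branch from 5-iodovanillin adds step 5.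

Steps most likely to fail

Step 7. What may go wrong: the nitroxide intercepts the aryl radical or the stannyl chain carrier before ring closure, so that conversion stalls or an uncyclized aryl–oxygen adduct forms, and the trans preference at C3 may be eroded at 70 °C. Fallback: setting out from 9, ring B is closed by an aerobic oxygenative radical cyclization (Bu3SnH, dry air, toluene, 0 °C to rt). Dissolved dioxygen is present only at millimolar level, so it cannot compete with cyclization yet still captures the primary radical. This should give the cyclized hydroperoxide F1, which is reduced in the same flask with PPh3 to the primary alcohol F2. AcOH/THF/H2O then releases the hydroxy aldehyde F3, and Knoevenagel–Doebner condensation (malonic acid, pyridine, piperidine) through the arylidenemalonic acid F4 comes back to the route at 17; the N–O cleavage step is then no longer needed.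

Step 6. What may go wrong: slow attack of the hindered, doubly ortho-substituted aryloxide and re-ionization of the electron-rich product ether by the catalyst erode branched selectivity and enantiomeric purity. Fallback: setting out from 2, CH2=CHMgBr (THF, −78 °C) gives the racemic allylic alcohol F5. Candida antarctica lipase B with vinyl acetate, following its usual enantiopreference for secondary alcohols, should acylate the (R)-enantiomer to the (R)-acetate F6, which is separated from unreacted (S)-alcohol. i-Bu2AlH (CH2Cl2, −78 °C) frees the (R)-alcohol F7. Mitsunobu coupling with phenol 7 (PPh3, DIAD, toluene, −20 °C, to hold back allylic transposition) should proceed with inversion and comes back to the route at 9.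

Step 5. What may go wrong: the free para-hydroxyl group deactivates the formyl group and labilizes the acetal, so acetalization stalls or reverts during isolation. Fallback: setting out from 6, the phenol is first acetylated (Ac2O, pyridine) to the aryl acetate F8, which is acetalized with ethylene glycol and TsOH under azeotropic water removal to the acetal acetate F9; K2CO3 in MeOH at 0 °C removes the acetate and comes back to the route at 7.

Further compounds
F1 | step 7 | {(2S,3R)-2-[3,5-dimethoxy-4-(triisopropylsilyloxy)phenyl]-5-(1,3-dioxolan-2-yl)-7-methoxy-2,3-dihydrobenzofuran-3-yl}methyl hydroperoxide | COc1cc([C@H]2Oc3c(OC)cc(C4OCCO4)cc3[C@@H]2COO)cc(OC)c1O[Si](C(C)C)(C(C)C)C(C)C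
F2 | step 7 | {(2S,3R)-2-[3,5-dimethoxy-4-(triisopropylsilyloxy)phenyl]-5-(1,3-dioxolan-2-yl)-7-methoxy-2,3-dihydrobenzofuran-3-yl}methanol | COc1cc([C@H]2Oc3c(OC)cc(C4OCCO4)cc3[C@@H]2CO)cc(OC)c1O[Si](C(C)C)(C(C)C)C(C)C
F3 | step 7 | (2S,3R)-2-[3,5-dimethoxy-4-(triisopropylsilyloxy)phenyl]-3-(hydroxymethyl)-7-methoxy-2,3-dihydrobenzofuran-5-carbaldehyde | COc1cc([C@H]2Oc3c(OC)cc(C=O)cc3[C@@H]2CO)cc(OC)c1O[Si](C(C)C)(C(C)C)C(C)C
F4 | step 7 | 2-{[(2S,3R)-2-[3,5-dimethoxy-4-(triisopropylsilyloxy)phenyl]-3-(hydroxymethyl)-7-methoxy-2,3-dihydrobenzofuran-5-yl]methylidene}propanedioic acid | COc1cc([C@H]2Oc3c(OC)cc(C=C(C(=O)O)C(=O)O)cc3[C@@H]2CO)cc(OC)c1O[Si](C(C)C)(C(C)C)C(C)C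
F5 | step 6 | rac-1-[3,5-dimethoxy-4-(triisopropylsilyloxy)phenyl]prop-2-en-1-ol | COc1cc(C(O)C=C)cc(OC)c1O[Si](C(C)C)(C(C)C)C(C)C
F6 | step 6 | (1R)-1-[3,5-dimethoxy-4-(triisopropylsilyloxy)phenyl]prop-2-en-1-yl acetate | COc1cc([C@@H](C=C)OC(C)=O)cc(OC)c1O[Si](C(C)C)(C(C)C)C(C)C
F7 | step 6 | (1R)-1-[3,5-dimethoxy-4-(triisopropylsilyloxy)phenyl]prop-2-en-1-ol | COc1cc([C@@H](C=C)O)cc(OC)c1O[Si](C(C)C)(C(C)C)C(C)C
F8 | step 5 | 4-formyl-2-iodo-6-methoxyphenyl acetate | COc1cc(C=O)cc(I)c1OC(C)=O
F9 | step 5 | 4-(1,3-dioxolan-2-yl)-2-iodo-6-methoxyphenyl acetate | COc1cc(C2OCCO2)cc(I)c1OC(C)=O
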